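Numbering: the chain runs C1 (CH2OH) to C16, with methyls on C3, C7, C11 and C15 and a methylidene on C14; the oxiranes are C2–C3 (trans) and C6–C7 (cis).
Retrosynthesis: both oxiranes go back to alkenes (2E and 6Z); the chain is then cut at C5–C6, at C12–C13 and C10=C11 in the right half, and at C4–C5 and C2–C3 in the left half.
Enabling feature: C6 is the CH of a cis-trisubstituted oxirane, so a latent (Z)-C6=C7 alkene, and it is bonded to the primary sp3 carbon C5; C5–C6 is thus the CH2–CH= link of a 1,5-diene (C2=C3/C6=C7), which a C5 radical from a 4-enoic acid and a (Z)-alkenyl iodide can form on nickel with retention.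
Forward: fragment A (C1–C5 plus a sacrificial carboxyl carbon) comes from a Grignard addition and a Johnson–Claisen rearrangement; fragment B (C6–C16) comes from pent-4-yn-1-ol by anti-carbometalation/iodination, Wittig olefination and allylboration; the halves are joined at C5–C6 by electrochemical decarboxylative alkenylation, then oxirane C2–C3 and oxirane C6–C7 are formed in that order.
Stereochemistry: 2E from the Claisen chair, 6Z from chelation-controlled carbometalation (kept through the coupling), 10E from the stabilised ylide, C12 (R) from the (+)-Ipc2B allyl reagent, C2/C3 (R,R) from Sharpless epoxidation with D-(−)-diethyl tartrate, C6/C7 (R,S) from Shi epoxidation of the Z-alkene.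
Key step: step 10

Remark: alcohol 3 is used as the racemate because its carbinol centre disappears in step 2; all other chiral compounds are single enantiomers as drawn.

Step 1
Reactants: 1 (tert-butyldimethylsilyloxy)acetaldehyde; 2 isopropenylmagnesium bromide (CH2=C(CH3)MgBr)
Product: 3 rac-1-[(tert-butyldimethylsilyl)oxy]-3-methylbut-3-en-2-ol
Conditions: THF, −78 to 0 °C; aq. NH4Cl work-up
Reagents that add atoms: none
Why: Grignard 1,2-addition of the alkenylmagnesium reagent to the unhindered α-silyloxy aldehyde should give the 2-methylallylic alcohol, whose racemic carbinol centre is erased in step 2.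

Step 2
Reactants: 3 rac-1-[(tert-butyldimethylsilyl)oxy]-3-methylbut-3-en-2-ol; 4 triethyl orthoacetate
Product: 7 ethyl (4E)-6-[(tert-butyldimethylsilyl)oxy]-4-methylhex-4-enoate, via mixed orthoester 5 (not isolated), via ketene acetal 6 (not isolated)
Conditions: 4 (excess), EtCO2H (cat.), 140 °C, EtOH distilled off
Reagents that add atoms: none
Why: Johnson–Claisen rearrangement, in which orthoester exchange and loss of ethanol give ketene acetal 6, whose chair-like [3,3] shift with the CH2OSi group equatorial should form C4–C5 and the 2E trisubstituted alkene.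

Step 3
Reactants: 7 ethyl (4E)-6-[(tert-butyldimethylsilyl)oxy]-4-methylhex-4-enoate
Product: 8 (4E)-6-[(tert-butyldimethylsilyl)oxy]-4-methylhex-4-enoic acid
Conditions: LiOH·H2O, THF/MeOH/H2O, rt; then 1 M HCl to pH 4, 0 °C
Reagents that add atoms: lithium hydroxide, [Li+].[OH-]
Why: Saponification of the unhindered ethyl ester should proceed cleanly, the primary allylic silyl ether being stable to aqueous LiOH and to brief acidification to pH 4.

Step 4
Reactants: 8 (4E)-6-[(tert-butyldimethylsilyl)oxy]-4-methylhex-4-enoic acid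
Product: 9 1,3-dioxoisoindolin-2-yl (4E)-6-[(tert-butyldimethylsilyl)oxy]-4-methylhex-4-enoate
Conditions: N-hydroxyphthalimide, i-PrN=C=N-i-Pr, DMAP (cat.), CH2Cl2, rt
Reagents that add atoms: N-hydroxyphthalimide, O=C1c2ccccc2C(=O)N1O
Why: Carbodiimide (Steglich-type) esterification with N-hydroxyphthalimide should give the redox-active ester that serves as the precursor of the C5 radical.

Step 5
Reactants: 10 pent-4-yn-1-ol
Product: 13 (4Z)-5-iodo-4-methylpent-4-en-1-ol, via syn-alkenylalane 11 (not isolated), via chelated Z-alkenylalane 12 (not isolated)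
Conditions: Me3Al (3 equiv), Cp2ZrCl2 (0.25 equiv), ClCH2CH2Cl, rt; AlCl3 (cat.), reflux; then I2, THF, −30 to 0 °C
Reagents that add atoms: trimethylaluminium, C[Al](C)C; iodine, II
Why: Zirconium-catalysed carboalumination (Negishi) adds CH3–Al syn across the alkyne with Al on the terminal carbon, the aluminium alkoxide then drives thermal isomerisation to the O-chelated alkenylalane with Al cis to the carbinol chain, and iodinolysis with retention should give the 4Z iodoalkene (the future 6Z geometry), a sequence known for homopropargylic alcohols and their next homologues.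

Step 6
Reactants: 13 (4Z)-5-iodo-4-methylpent-4-en-1-ol
Product: 14 (4Z)-5-iodo-4-methylpent-4-enal
Conditions: Dess–Martin periodinane, CH2Cl2, 0 °C to rt
Reagents that add atoms: none
Why: Dess–Martin oxidation should convert the primary alcohol into the aldehyde under neutral conditions without touching the iodoalkene.

Step 7
Reactants: 14 (4Z)-5-iodo-4-methylpent-4-enal; 15 2-(triphenylphosphoranylidene)propanal
Product: 16 (2E,6Z)-7-iodo-2,6-dimethylhepta-2,6-dienal
Conditions: toluene, 90 °C
Reagents that add atoms: none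
Why: Wittig olefination with the stabilised α-methyl formyl ylide is E-selective and should set the future 10E alkene, the product enal being much less reactive towards the ylide than aldehyde 14.

Step 8
Reactants: 16 (2E,6Z)-7-iodo-2,6-dimethylhepta-2,6-dienal; 17 2,3-dimethylbut-1-ene
Product: 21 (4R,5E,9Z)-10-iodo-5,9-dimethyl-2-(propan-2-yl)deca-1,5,9-trien-4-ol, via 2-isopropylallylpotassium 18 (not isolated), via allyl-diisopinocampheylborane 19 (not isolated), via borinate ester 20 (not isolated)
Conditions: 17, n-BuLi, KOtBu, THF, −78 to −45 °C; (+)-Ipc2BOMe, −78 °C; BF3·OEt2; 16, −78 °C; then NaOH, H2O2, 0 °C to rt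
Reagents that add atoms: none
Why: Brown-type asymmetric allylboration, in which potassiation of 17 at its allylic methyl group, transmetalation to the (+)-Ipc2B reagent 19 and a closed chair (Zimmerman–Traxler) transition state should deliver the 2-isopropylallyl group to the Re face of the enal and give the 4R carbinol (C12 of the target).

Step 9
Reactants: 21 (4R,5E,9Z)-10-iodo-5,9-dimethyl-2-(propan-2-yl)deca-1,5,9-trien-4-ol
Product: 22 tert-butyl{[(4R,5E,9Z)-10-iodo-5,9-dimethyl-2-(propan-2-yl)deca-1,5,9-trien-4-yl]oxy}dimethylsilane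
Conditions: TBSOTf, 2,6-lutidine, CH2Cl2, −78 to 0 °C
Reagents that add atoms: tert-butyldimethylsilyl trifluoromethanesulfonate, CC(C)(C)[Si](C)(C)OS(=O)(=O)C(F)(F)F
Why: Silylation of the hindered secondary allylic alcohol with the silyl triflate should be clean, and the ether masks C12–OH for the nickel step and later blocks titanium-directed epoxidation of C10=C11.

Step 10
Reactants: 9 1,3-dioxoisoindolin-2-yl (4E)-6-[(tert-butyldimethylsilyl)oxy]-4-methylhex-4-enoate (1.5 equiv); 22 tert-butyl{[(4R,5E,9Z)-10-iodo-5,9-dimethyl-2-(propan-2-yl)deca-1,5,9-trien-4-yl]oxy}dimethylsilane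
Product: 23 (2E,6Z,10E,12R)-1,12-bis[(tert-butyldimethylsilyl)oxy]-3,7,11,15-tetramethyl-14-methylidenehexadeca-2,6,10-triene
Conditions: NiCl2·6H2O (20 mol %), 2,2'-bipyridine (20 mol %), AgNO3 (0.3 equiv), LiCl, DMF, undivided cell, Mg anode, reticulated vitreous carbon cathode, constant current, rt
Reagents that add atoms: none
Why: Cathodic reduction gives low-valent bipyridine-ligated nickel, which inserts into the C6–I bond of 22 with retention, while single-electron reduction of 9 releases phthalimide anion, CO2 and the primary C5 radical; capture of this radical by the alkenylnickel species and reductive elimination from trivalent nickel should form C5–C6. The closest known reaction type is the nickel-electrocatalytic decarboxylative alkenylation of redox-active esters with alkenyl iodides on a silver-modified cathode, as used for 1,5-diene (polyprenoid) chains. No ring is closed and no stereocentre is created; the stereochemical element at stake is the 6Z geometry, which the alkenyl–nickel bond carries over unchanged from the iodoalkene and which later encodes the cis C6–C7 oxirane. The step needs cross-coupling over homocoupling and intact 2E, 6Z and 10E alkenes. The excess of 9 covers radical dimerisation, both allylic oxygens are silyl ethers (no ionisation to allylnickel species, as esters would allow), there is no conjugated acceptor for the C5 radical, and its only intramolecular path, 3-exo closure onto C3, is slow, reversible and returns the same radical.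

Step 11
Reactants: 23 (2E,6Z,10E,12R)-1,12-bis[(tert-butyldimethylsilyl)oxy]-3,7,11,15-tetramethyl-14-methylidenehexadeca-2,6,10-triene
Product: 24 (2E,6Z,10E,12R)-12-[(tert-butyldimethylsilyl)oxy]-3,7,11,15-tetramethyl-14-methylidenehexadeca-2,6,10-trien-1-ol
Conditions: HF·pyridine, pyridine, THF, 0 °C
Reagents that add atoms: none
Why: Buffered fluoride should cleave the unhindered primary allylic silyl ether much faster than the secondary one flanked by the C11 methyl and the C13 branch (steric differentiation of silyl ethers), at a stage where no oxirane is yet present.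

Step 12
Reactants: 24 (2E,6Z,10E,12R)-12-[(tert-butyldimethylsilyl)oxy]-3,7,11,15-tetramethyl-14-methylidenehexadeca-2,6,10-trien-1-ol
Product: 25 (2R,3R,6Z,10E,12R)-12-[(tert-butyldimethylsilyl)oxy]-2,3-epoxy-3,7,11,15-tetramethyl-14-methylidenehexadeca-6,10-dien-1-ol
Conditions: Ti(OiPr)4 (10 mol %), D-(−)-diethyl tartrate (12 mol %), t-BuOOH, 4 Å MS, CH2Cl2, −20 °C
Reagents that add atoms: tert-butyl hydroperoxide, CC(C)(C)OO
Why: Sharpless asymmetric epoxidation, in which the titanium–tartrate complex binds the C1 hydroxyl and delivers oxygen only to the C2=C3 allylic alkene, should give the (2R,3R) oxirane with D-(−)-diethyl tartrate, the other alkenes having no free allylic hydroxyl.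

Step 13
Reactants: 25 (2R,3R,6Z,10E,12R)-12-[(tert-butyldimethylsilyl)oxy]-2,3-epoxy-3,7,11,15-tetramethyl-14-methylidenehexadeca-6,10-dien-1-ol
Product: 26 (2R,3R,6R,7S,10E,12R)-12-[(tert-butyldimethylsilyl)oxy]-2,3:6,7-diepoxy-3,7,11,15-tetramethyl-14-methylidenehexadec-10-en-1-ol
Conditions: 1,2:4,5-di-O-isopropylidene-β-D-erythro-2,3-hexodiulo-2,6-pyranose (0.3 equiv), Oxone (2KHSO5·KHSO4·K2SO4), K2CO3, Bu4NHSO4, MeCN/CH2(OMe)2, aq. Na2B4O7/Na2EDTA buffer, −10 to 0 °C
Reagents that add atoms: potassium peroxymonosulfate (active salt of Oxone), [K+].[O-]S(=O)(=O)OO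
Why: Shi epoxidation, in which the chiral dioxirane from the D-fructose-derived ketone attacks the most electron-rich unhindered trisubstituted alkene C6=C7 through the spiro transition state that places the vinylic H-6 next to the spiro ketal, should give the cis (6R,7S) oxirane from the Z-alkene, while C10=C11 is deactivated and shielded by its allylic silyloxy group and the 1,1-disubstituted C14 methylidene is intrinsically slower.

Step 14
Reactants: 26 (2R,3R,6R,7S,10E,12R)-12-[(tert-butyldimethylsilyl)oxy]-2,3:6,7-diepoxy-3,7,11,15-tetramethyl-14-methylidenehexadec-10-en-1-ol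
Product: 27 (2R,3R,6R,7S,10E,12R)-2,3:6,7-diepoxy-3,7,11,15-tetramethyl-14-methylidenehexadec-10-ene-1,12-diol (CNP0156678.1)
Conditions: Bu4NF, AcOH, THF, 0 °C to rt
Reagents that add atoms: none
Why: Fluoride-mediated desilylation buffered with acetic acid should free C12–OH without opening or migrating either oxirane.

Compound list
1 | (tert-butyldimethylsilyloxy)acetaldehyde | O=CCO[Si](C)(C)C(C)(C)C | starting material
2 | isopropenylmagnesium bromide | C=C(C)[Mg]Br | starting material
3 | rac-1-[(tert-butyldimethylsilyl)oxy]-3-methylbut-3-en-2-ol | C=C(C)C(O)CO[Si](C)(C)C(C)(C)C | intermediate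
4 | triethyl orthoacetate | CC(OCC)(OCC)OCC | starting material
5 | mixed orthoester, 1,1-diethoxyethyl ether of 3 | C=C(C)C(CO[Si](C)(C)C(C)(C)C)OC(C)(OCC)OCC | intermediate (not isolated)
6 | ketene acetal, 1-ethoxyvinyl ether of 3 | C=C(C)C(CO[Si](C)(C)C(C)(C)C)OC(=C)OCC | intermediate (not isolated)
7 | ethyl (4E)-6-[(tert-butyldimethylsilyl)oxy]-4-methylhex-4-enoate | CCOC(=O)CC/C(C)=C/CO[Si](C)(C)C(C)(C)C | intermediate
8 | (4E)-6-[(tert-butyldimethylsilyl)oxy]-4-methylhex-4-enoic acid | OC(=O)CC/C(C)=C/CO[Si](C)(C)C(C)(C)C | intermediate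
9 | 1,3-dioxoisoindolin-2-yl (4E)-6-[(tert-butyldimethylsilyl)oxy]-4-methylhex-4-enoate | O=C(CC/C(C)=C/CO[Si](C)(C)C(C)(C)C)ON1C(=O)c2ccccc2C1=O | intermediate
10 | pent-4-yn-1-ol | C#CCCCO | starting material
11 | syn-alkenylalane, dimethylaluminium alkoxide of (4E)-5-(dimethylalumanyl)-4-methylpent-4-en-1-ol | C[Al](C)OCCC/C(C)=C/[Al](C)C | intermediate (not isolated)
12 | chelated Z-alkenylalane, 2,6-dimethyl-1-oxa-2-aluminacyclohept-3-ene (methyl on Al and on the ring alkene carbon C4) | CC1=C[Al](C)OCCC1 | intermediate (not isolated)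
13 | (4Z)-5-iodo-4-methylpent-4-en-1-ol | OCCC/C(C)=C\I | intermediate
14 | (4Z)-5-iodo-4-methylpent-4-enal | O=CCC/C(C)=C\I | intermediate
15 | 2-(triphenylphosphoranylidene)propanal | CC(C=O)=P(c1ccccc1)(c1ccccc1)c1ccccc1 | starting material
16 | (2E,6Z)-7-iodo-2,6-dimethylhepta-2,6-dienal | O=C/C(C)=C/CC/C(C)=C\I | intermediate
17 | 2,3-dimethylbut-1-ene | C=C(C)C(C)C | starting material
18 | 2-isopropylallylpotassium | [K+].[CH2-]C(=C)C(C)C | intermediate (not isolated)
19 | (2-isopropylallyl)bis(isopinocampheyl)borane, Ipc groups of the (+)-Ipc2B series from (−)-α-pinene | C=C(CB([C@H]1C[C@H]2C[C@@H]([C@@H]1C)C2(C)C)[C@H]1C[C@H]2C[C@@H]([C@@H]1C)C2(C)C)C(C)C | intermediate (not isolated)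
20 | bis(isopinocampheyl)borinate ester of 21 | C=C(C[C@@H](OB([C@H]1C[C@H]2C[C@@H]([C@@H]1C)C2(C)C)[C@H]1C[C@H]2C[C@@H]([C@@H]1C)C2(C)C)/C(C)=C/CC/C(C)=C\I)C(C)C | intermediate (not isolated)
21 | (4R,5E,9Z)-10-iodo-5,9-dimethyl-2-(propan-2-yl)deca-1,5,9-trien-4-ol | C=C(C[C@@H](O)/C(C)=C/CC/C(C)=C\I)C(C)C | intermediate
22 | tert-butyl{[(4R,5E,9Z)-10-iodo-5,9-dimethyl-2-(propan-2-yl)deca-1,5,9-trien-4-yl]oxy}dimethylsilane | C=C(C[C@@H](O[Si](C)(C)C(C)(C)C)/C(C)=C/CC/C(C)=C\I)C(C)C | intermediate
23 | (2E,6Z,10E,12R)-1,12-bis[(tert-butyldimethylsilyl)oxy]-3,7,11,15-tetramethyl-14-methylidenehexadeca-2,6,10-triene | C=C(C[C@@H](O[Si](C)(C)C(C)(C)C)/C(C)=C/CC/C(C)=C\CC/C(C)=C/CO[Si](C)(C)C(C)(C)C)C(C)C | intermediate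
24 | (2E,6Z,10E,12R)-12-[(tert-butyldimethylsilyl)oxy]-3,7,11,15-tetramethyl-14-methylidenehexadeca-2,6,10-trien-1-ol | C=C(C[C@@H](O[Si](C)(C)C(C)(C)C)/C(C)=C/CC/C(C)=C\CC/C(C)=C/CO)C(C)C | intermediate
25 | (2R,3R,6Z,10E,12R)-12-[(tert-butyldimethylsilyl)oxy]-2,3-epoxy-3,7,11,15-tetramethyl-14-methylidenehexadeca-6,10-dien-1-ol | C=C(C[C@@H](O[Si](C)(C)C(C)(C)C)/C(C)=C/CC/C(C)=C\CC[C@@]1(C)O[C@@H]1CO)C(C)C | intermediate
26 | (2R,3R,6R,7S,10E,12R)-12-[(tert-butyldimethylsilyl)oxy]-2,3:6,7-diepoxy-3,7,11,15-tetramethyl-14-methylidenehexadec-10-en-1-ol | C=C(C[C@@H](O[Si](C)(C)C(C)(C)C)/C(C)=C/CC[C@]1(C)O[C@@H]1CC[C@@]1(C)O[C@@H]1CO)C(C)C | intermediate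
27 | (2R,3R,6R,7S,10E,12R)-2,3:6,7-diepoxy-3,7,11,15-tetramethyl-14-methylidenehexadec-10-ene-1,12-diol (CNP0156678.1) | C=C(C[C@@H](O)/C(C)=C/CC[C@]1(C)O[C@@H]1CC[C@@]1(C)O[C@@H]1CO)C(C)C | target

Total step count: 14 (steps 1–4 give fragment A, steps 5–9 give fragment B, steps 10–14 are the union and endgame).
Longest linear sequence: 10 steps (steps 5–14, from pent-4-yn-1-ol 10).

Steps most likely to fail

Step 10. The radical coupling may lose material through dimerisation or hydrogen abstraction of the C5 radical, through hydrodehalogenation or homocoupling of the iodoalkene, or through erosion of the 2E geometry by reversible 3-exo cyclisation of the homoallylic radical. The fallback makes the same C5–C6 bond by a two-electron B-alkyl Suzuki–Miyaura coupling. It sets out from aldehyde 1 and ylide 15: Wittig olefination (CH2Cl2, rt) should give (2E)-4-[(tert-butyldimethylsilyl)oxy]-2-methylbut-2-enal F1. Methylenation (Ph3PCH3Br, KN(SiMe3)2, THF, −78 to 0 °C) should give tert-butyldimethyl{[(2E)-3-methylpenta-2,4-dien-1-yl]oxy}silane F2. 9-BBN-H (THF, 0 °C to rt) should hydroborate only the monosubstituted C4=C5 vinyl group, with boron on C5, giving 9-{(3E)-5-[(tert-butyldimethylsilyl)oxy]-3-methylpent-3-en-1-yl}-9-borabicyclo[3.3.1]nonane F3, which is not isolated. Addition of 22, Pd(dppf)Cl2, AsPh3 and aqueous Cs2CO3 in DMF/THF at rt should then couple with retention of the Z geometry, and the route is rejoined at 23.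

Step 13. The free 2,3-epoxy alcohol may suffer base-induced epoxide migration or hydrolysis in the pH 10.5 aqueous medium, and the dioxirane may over-oxidise the remaining alkenes when the polar substrate reacts sluggishly. The fallback changes the order of oxygenation so that the dioxirane meets a fully silylated, lipophilic substrate in which both flanking trisubstituted alkenes carry deactivating allylic silyloxy groups. It sets out from 23: Shi epoxidation under the conditions of step 13 should give (2E,6R,7S,10E,12R)-1,12-bis[(tert-butyldimethylsilyl)oxy]-6,7-epoxy-3,7,11,15-tetramethyl-14-methylidenehexadeca-2,10-diene F4. NH4F in MeOH at rt should then remove only the primary silyl group without acid, giving (2E,6R,7S,10E,12R)-12-[(tert-butyldimethylsilyl)oxy]-6,7-epoxy-3,7,11,15-tetramethyl-14-methylidenehexadeca-2,10-dien-1-ol F5. Sharpless epoxidation (Ti(OiPr)4, D-(−)-diethyl tartrate, t-BuOOH, 4 Å MS, CH2Cl2, −20 °C) returns to the route at 26.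

Step 8. Facial selectivity of the allyl transfer may be poor because the 2-isopropyl group crowds the chair transition state, or the metalation of 17 may be incompletely selective, so that 21 is formed with insufficient enantiomeric purity. The fallback sets the carbinol centre by reduction instead of by C–C bond formation. It sets out from 21 of low enantiomeric purity: Dess–Martin oxidation (CH2Cl2, 0 °C) should give (5E,9Z)-10-iodo-5,9-dimethyl-2-(propan-2-yl)deca-1,5,9-trien-4-one F6, handled without base to avoid conjugation of the methylidene. Corey–Bakshi–Shibata reduction ((S)-2-methyl-CBS-oxazaborolidine (cat.), catecholborane, toluene, −78 °C), with the alkenyl group acting as the large substituent, should return 21 as the 4R alcohol.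

Further compounds
F1 | step 10 | (2E)-4-[(tert-butyldimethylsilyl)oxy]-2-methylbut-2-enal | O=C/C(C)=C/CO[Si](C)(C)C(C)(C)C
F2 | step 10 | tert-butyldimethyl{[(2E)-3-methylpenta-2,4-dien-1-yl]oxy}silane | C=C/C(C)=C/CO[Si](C)(C)C(C)(C)C
F3 | step 10 | 9-{(3E)-5-[(tert-butyldimethylsilyl)oxy]-3-methylpent-3-en-1-yl}-9-borabicyclo[3.3.1]nonane | B1(CC/C(C)=C/CO[Si](C)(C)C(C)(C)C)C2CCCC1CCC2
F4 | step 13 | (2E,6R,7S,10E,12R)-1,12-bis[(tert-butyldimethylsilyl)oxy]-6,7-epoxy-3,7,11,15-tetramethyl-14-methylidenehexadeca-2,10-diene | C=C(C[C@@H](O[Si](C)(C)C(C)(C)C)/C(C)=C/CC[C@]1(C)O[C@@H]1CC/C(C)=C/CO[Si](C)(C)C(C)(C)C)C(C)C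
F5 | step 13 | (2E,6R,7S,10E,12R)-12-[(tert-butyldimethylsilyl)oxy]-6,7-epoxy-3,7,11,15-tetramethyl-14-methylidenehexadeca-2,10-dien-1-ol | C=C(C[C@@H](O[Si](C)(C)C(C)(C)C)/C(C)=C/CC[C@]1(C)O[C@@H]1CC/C(C)=C/CO)C(C)C
F6 | step 8 | (5E,9Z)-10-iodo-5,9-dimethyl-2-(propan-2-yl)deca-1,5,9-trien-4-one | C=C(CC(=O)/C(C)=C/CC/C(C)=C\I)C(C)C
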